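Locants: carbocycle C1 (quaternary oxirane C), C2 (oxirane CH), C3 (CHOH), C4 (C–CH2OH), C5 (=CH), C6 (CHOH); chain C7 (CHOH), C8=C9(CH3), C10=C11; ring A = the trimethylcyclohexenol.
Enabling feature: in the 7-oxabicyclo[4.1.0]hept-3-ene core, carbinol C3, ring olefin C4=C5 and the CH2OH on C4 form a cyclic α-(hydroxyalkyl)acrylate (Morita–Baylis–Hillman) retron sitting directly on oxirane carbon C2. The six-membered ring is therefore cut at C3–C4 to an open chain carrying an oxirane carbaldehyde (C3) and an alkynoate (C5≡C4–CO2Me).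
Further cuts: C5–C6 and C1–C7 (two catalytic asymmetric alkynylations), C1–C6 (formylation of a C1 alkenyl metal, with HC≡C–CH2O as the C1–C3 linchpin), C9–C10 (Suzuki–Miyaura), and the ring A C–C bond (epoxide–olefin cyclization of geranyl acetate).
Forward order of rings: ring A (step 2), oxirane (step 15), carbocycle C1–C6 last (step 18, a hydride-triggered reductive aldol closure that also fixes C4=C5, the carbon substituent on C4, and C3).
Stereochemistry: ring A from Shi epoxidation plus chair cyclization; C7 and C6 from Zn–ProPhenol alkynylations; C1/C2 from a matched Sharpless epoxidation directed by O7; C3 from the oxirane in the key step; olefin geometries from trans-hydroalumination, trans-hydrostannation and stereoretentive couplings.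

Key step: step 18

Assumption: (R,R)-ProPhenol/Me2Zn is taken to deliver an alkynyl group to the Re face of an enal and (S,S)-ProPhenol to the Si face. If the sense proves opposite on these substrates, the two commercial ligand antipodes are exchanged.
Abbreviations and remark: TBS = tert-butyldimethylsilyl, TES = triethylsilyl, RA = (1S,5R)-5-(TBSO)-2,6,6-trimethylcyclohex-2-en-1-yl. The CIP descriptors of the two oxirane carbons change along 22–28 only because substituent priorities change; the spatial arrangement stays the same.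

Step 1
Reactants: 1 geranyl acetate
Product: 2 (2E,6R)-6,7-epoxy-3,7-dimethyloct-2-en-1-yl acetate
Conditions: D-fructose-derived Shi ketone (30 mol %), Oxone, K2CO3, Bu4NHSO4 (cat.), MeCN–DMM/aq. borate–EDTA buffer, 0 °C
Reagents that add atoms: potassium peroxymonosulfate (active component of Oxone), [K+].[O-]S(=O)(=O)OO
Why: Shi asymmetric epoxidation, in which the chiral dioxirane attacks the electron-rich 6,7-olefin in preference to the 2,3-olefin deactivated by the allylic acetate, and the spiro transition state of the D-fructose-derived catalyst sets the 6R centre.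

Step 2
Reactants: 2 (2E,6R)-6,7-epoxy-3,7-dimethyloct-2-en-1-yl acetate
Product: 3 [(1S,5R)-5-hydroxy-2,6,6-trimethylcyclohex-2-en-1-yl]methyl acetate
Conditions: ZrCl4 (1.0 equiv), CH2Cl2, 0 °C; then H2O
Reagents that add atoms: none
Why: Lewis-acid-triggered epoxide–olefin cationic cyclization, in which ionisation at the tertiary oxirane carbon leaves the 6R C–O bond untouched, the E-olefin adds through a chair that places C–O and CH2OAc equatorial and hence cis (new centre 1S), and loss of a ring CH2 proton gives the endocyclic olefin.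

Step 3
Reactants: 3 [(1S,5R)-5-hydroxy-2,6,6-trimethylcyclohex-2-en-1-yl]methyl acetate
Product: 4 (RA)methyl acetate
Conditions: TBSOTf, 2,6-lutidine, CH2Cl2, 0 °C
Reagents that add atoms: tert-butyldimethylsilyl triflate, CC(C)(C)[Si](C)(C)OS(=O)(=O)C(F)(F)F
Why: Standard silylation of a hindered secondary alcohol with the silyl triflate, which touches no stereocentre.

Step 4
Reactants: 4 (RA)methyl acetate
Product: 5 (RA)methanol
Conditions: K2CO3 (cat.), MeOH, rt
Reagents that add atoms: none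
Why: Base-catalysed transesterification (methanolysis) removes the primary acetate while the TBS ether and the ring olefin stay intact.

Step 5
Reactants: 5 (RA)methanol
Product: 6 (1S,5R)-5-(TBSO)-2,6,6-trimethylcyclohex-2-ene-1-carbaldehyde
Conditions: Dess–Martin periodinane, NaHCO3, CH2Cl2, 0 °C
Reagents that add atoms: none
Why: Dess–Martin oxidation under buffered non-basic conditions should give the β,γ-unsaturated aldehyde without epimerising the α-centre or moving the olefin into conjugation.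

Step 6
Reactants: 6 (1S,5R)-5-(TBSO)-2,6,6-trimethylcyclohex-2-ene-1-carbaldehyde
Product: 7 2-[(E)-2-(RA)ethenyl]-4,4,5,5-tetramethyl-1,3,2-dioxaborolane
Conditions: Cl2CHBpin, CrCl2, LiI, THF, rt
Reagents that add atoms: 2-(dichloromethyl)-4,4,5,5-tetramethyl-1,3,2-dioxaborolane, CC1(C)OB(C(Cl)Cl)OC1(C)C
Why: Takai–Utimoto olefination, whose gem-dichromium boronate reagent is non-basic so that the α-centre is kept, and which gives the E-alkenylboronate by elimination from the less crowded adduct.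

Step 7
Reactants: 8 but-2-yn-1-ol
Product: 10 (Z)-3-iodobut-2-en-1-ol, via sodium alkenylalanate 9 (not isolated)
Conditions: Red-Al, Et2O, 0 °C to rt; then I2, THF, −78 to 0 °C
Reagents that add atoms: iodine, II
Why: Alkoxide-directed trans-hydroalumination of a propargylic alcohol places aluminium on the distal alkyne carbon in a five-membered alanate, and iodinolysis with retention gives the Z-iodide.

Step 8
Reactants: 7 2-[(E)-2-(RA)ethenyl]-4,4,5,5-tetramethyl-1,3,2-dioxaborolane; 10 (Z)-3-iodobut-2-en-1-ol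
Product: 11 (2Z,4E)-3-methyl-5-(RA)penta-2,4-dien-1-ol
Conditions: Pd(PPh3)4 (5 mol %), aq. NaOH, THF, rt
Reagents that add atoms: none
Why: Suzuki–Miyaura coupling of two alkenyl partners proceeds with retention at both sp2 carbons and so forms C9–C10 as the 2Z,4E-diene.

Step 9
Reactants: 11 (2Z,4E)-3-methyl-5-(RA)penta-2,4-dien-1-ol
Product: 12 (2Z,4E)-3-methyl-5-(RA)penta-2,4-dienal
Conditions: MnO2, CH2Cl2, rt
Reagents that add atoms: none
Why: Selective allylic oxidation with MnO2 is neutral enough to keep the Z-geometry of the trisubstituted enal.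

Step 10
Reactants: 12 (2Z,4E)-3-methyl-5-(RA)penta-2,4-dienal; 13 triethyl(prop-2-yn-1-yloxy)silane
Product: 14 (4S,5Z,7E)-6-methyl-8-(RA)-1-(triethylsilyloxy)octa-5,7-dien-2-yn-4-ol
Conditions: (R,R)-ProPhenol (20 mol %), Me2Zn, Ph3PO (40 mol %), toluene, 4 °C; then H2O
Reagents that add atoms: none
Why: Zinc–ProPhenol-catalysed asymmetric alkynylation of an α,β-unsaturated aldehyde, in which the dinuclear zinc complex binds aldehyde and alkynylzinc side by side and delivers the alkyne to the Re face, forming C1–C7 and setting C7 as S.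

Step 11
Reactants: 14 (4S,5Z,7E)-6-methyl-8-(RA)-1-(triethylsilyloxy)octa-5,7-dien-2-yn-4-ol
Product: 16 (2Z,4S,5Z,7E)-3-iodo-6-methyl-8-(RA)-1-(triethylsilyloxy)octa-2,5,7-trien-4-ol, via alkenylstannane 15 (not isolated)
Conditions: [Cp*RuCl]4 (2.5 mol %), Bu3SnH, CH2Cl2, rt; then I2 (1.0 equiv), −78 to 0 °C
Reagents that add atoms: iodine, II
Why: Ruthenium-catalysed hydroxyl-directed trans-hydrostannation puts tin on the alkyne carbon next to the free carbinol (C1) and hydrogen on C2 from the opposite side, and iododestannylation with retention leaves iodine cis to C3.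

Step 12
Reactants: 16 (2Z,4S,5Z,7E)-3-iodo-6-methyl-8-(RA)-1-(triethylsilyloxy)octa-2,5,7-trien-4-ol
Product: 18 (2Z)-2-[(1S,2Z,4E)-1-hydroxy-3-methyl-5-(RA)penta-2,4-dien-1-yl]-4-(triethylsilyloxy)but-2-enal, via dilithio species 17 (not isolated)
Conditions: t-BuLi (3.1 equiv), Et2O, −78 °C; then DMF, −78 to 0 °C; H2O
Reagents that add atoms: N,N-dimethylformamide, CN(C)C=O
Why: Iodine–lithium exchange with retention of olefin geometry followed by formylation with DMF installs C6 cis to C3, the low temperature in ether suppressing a 1,4-O-to-C shift of the triethylsilyl group.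

Step 13
Reactants: 18 (2Z)-2-[(1S,2Z,4E)-1-hydroxy-3-methyl-5-(RA)penta-2,4-dien-1-yl]-4-(triethylsilyloxy)but-2-enal; 19 methyl propiolate
Product: 20 methyl (4S,5Z)-4-hydroxy-5-[(1S,2Z,4E)-1-hydroxy-3-methyl-5-(RA)penta-2,4-dien-1-yl]-7-(triethylsilyloxy)hept-5-en-2-ynoate
Conditions: (S,S)-ProPhenol (20 mol %), Me2Zn (excess), Ph3PO (40 mol %), toluene, 4 °C; then H2O
Reagents that add atoms: none
Why: Second zinc–ProPhenol alkynylation, a reaction type for which methyl propiolate and α-branched enals are favoured partners, with the antipodal ligand sending the alkynyl group to the Si face so that C5–C6 forms and C6 is set as S under catalyst control.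

Step 14
Reactants: 20 methyl (4S,5Z)-4-hydroxy-5-[(1S,2Z,4E)-1-hydroxy-3-methyl-5-(RA)penta-2,4-dien-1-yl]-7-(triethylsilyloxy)hept-5-en-2-ynoate
Product: 21 methyl (4S,5Z)-4-(TBSO)-5-[(1S,2Z,4E)-1-hydroxy-3-methyl-5-(RA)penta-2,4-dien-1-yl]-7-(triethylsilyloxy)hept-5-en-2-ynoate
Conditions: TBSCl (1.05 equiv), imidazole, CH2Cl2, 0 °C
Reagents that add atoms: tert-butyldimethylsilyl chloride, CC(C)(C)[Si](C)(C)Cl
Why: Chemoselective silylation, since the C6 hydroxyl flanked by the rod-like electron-poor alkyne is more acidic and less hindered than the C7 hydroxyl, which is shielded by the cis substituent on C9, so that one equivalent of silyl chloride should cap O6 first.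

Step 15
Reactants: 21 methyl (4S,5Z)-4-(TBSO)-5-[(1S,2Z,4E)-1-hydroxy-3-methyl-5-(RA)penta-2,4-dien-1-yl]-7-(triethylsilyloxy)hept-5-en-2-ynoate
Product: 22 methyl (4S)-4-(TBSO)-4-{(2S,3S)-2-[(1S,2Z,4E)-1-hydroxy-3-methyl-5-(RA)penta-2,4-dien-1-yl]-3-[(triethylsilyloxy)methyl]oxiran-2-yl}but-2-ynoate
Conditions: Ti(Oi-Pr)4 (20 mol %), L-(+)-DIPT (24 mol %), t-BuOOH, 4 Å MS, CH2Cl2, −20 °C
Reagents that add atoms: tert-butyl hydroperoxide, CC(C)(C)OO
Why: Sharpless asymmetric epoxidation in its matched kinetic-resolution manifold, because the 7S carbinol is the fast-reacting antipode for L-(+)-tartrate and C1=C2 carries no substituent cis to C7, so oxygen arrives on the face giving the erythro C7/C1 relationship and sets C1 and C2, whereas C8=C9 is the mismatched cis-substituted olefin of the same carbinol and O6 is blocked.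

Step 16
Reactants: 22 methyl (4S)-4-(TBSO)-4-{(2S,3S)-2-[(1S,2Z,4E)-1-hydroxy-3-methyl-5-(RA)penta-2,4-dien-1-yl]-3-[(triethylsilyloxy)methyl]oxiran-2-yl}but-2-ynoate
Product: 23 methyl (4S)-4-(TBSO)-4-{(2R,3S)-2-[(1S,2Z,4E)-1-(TBSO)-3-methyl-5-(RA)penta-2,4-dien-1-yl]-3-[(triethylsilyloxy)methyl]oxiran-2-yl}but-2-ynoate
Conditions: TBSOTf, 2,6-lutidine (excess), CH2Cl2, −78 to 0 °C
Reagents that add atoms: tert-butyldimethylsilyl triflate, CC(C)(C)[Si](C)(C)OS(=O)(=O)C(F)(F)F
Why: Silylation of the hindered epoxy alcohol with the silyl triflate and an excess of hindered base removes the last proton source before the key step without opening the oxirane.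

Step 17
Reactants: 23 methyl (4S)-4-(TBSO)-4-{(2R,3S)-2-[(1S,2Z,4E)-1-(TBSO)-3-methyl-5-(RA)penta-2,4-dien-1-yl]-3-[(triethylsilyloxy)methyl]oxiran-2-yl}but-2-ynoate
Product: 24 methyl (4S)-4-(TBSO)-4-{(2R,3R)-3-formyl-2-[(1S,2Z,4E)-1-(TBSO)-3-methyl-5-(RA)penta-2,4-dien-1-yl]oxiran-2-yl}but-2-ynoate
Conditions: (COCl)2, DMSO, CH2Cl2, −78 to −40 °C; then Et3N, −78 °C to rt
Reagents that add atoms: none
Why: Swern oxidation applied directly to a primary triethylsilyl ether, in which the chlorosulfonium salt desilylates and oxidises the unhindered primary TES ether in one operation while secondary TBS ethers are inert, and the oxirane carbaldehyde formed cannot epimerise.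

Step 18
Reactants: 24 methyl (4S)-4-(TBSO)-4-{(2R,3R)-3-formyl-2-[(1S,2Z,4E)-1-(TBSO)-3-methyl-5-(RA)penta-2,4-dien-1-yl]oxiran-2-yl}but-2-ynoate
Product: 26 methyl (1R,2S,3R,6S)-1,2-epoxy-3-hydroxy-6-(TBSO)-1-[(1S,2Z,4E)-1-(TBSO)-3-methyl-5-(RA)penta-2,4-dien-1-yl]cyclohex-4-ene-4-carboxylate (core locants), via copper(I) allenolate 25 (not isolated)
Conditions: [(Ph3P)CuH]6 (0.2 equiv, 1.2 equiv Cu–H), degassed toluene, −40 to 0 °C; then aq. NH4Cl
Reagents that add atoms: none
Why: Proposed new method: The soft copper hydride transfers hydride to C5 of the polarised alkynoate (conjugate hydrocupration), and the resulting α-cuprio enoate/copper allenolate 25, which is linear at C4 and so free of any E/Z constraint, adds through C4 to the tethered oxirane carbaldehyde C3 to give a copper aldolate that is protonated on work-up. The closest known reaction types are the copper-hydride-induced reductive aldol cyclization of alkynediones to cyclic β-hydroxy enones and the intermolecular aldol trapping of α-metallated acrylates made by conjugate hydrometalation of alkynoates; what is new is the ester donor combined with an epoxy-aldehyde acceptor. The carbocycle C1–C6 closes in a 6-(enolexo)-exo-trig mode, and the cis-oxirane, acting like a Z-olefin, holds C3 and C6 on the same side so that only a six-membered ring with an endocyclic C4=C5 bond can form. The one new stereocentre, C3, is controlled by the oxirane: in the Cornforth-type rotamer the C3=O dipole points away from the C2–O bond while the tether delivers C4 gauche to C1, so the alkoxide ends up anti to the oxirane oxygen (3R). The step needs chemoselectivity of the hydride for the alkynoate over aldehyde, oxirane, diene and product enoate, which should be secured by the phosphine-ligated soft hydride used in slight excess at low temperature, by the absence of any proton source (all hydroxyls silylated), and by the steric shielding of the trisubstituted enoate in 26.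

Step 19
Reactants: 26 methyl (1R,2S,3R,6S)-1,2-epoxy-3-hydroxy-6-(TBSO)-1-[(1S,2Z,4E)-1-(TBSO)-3-methyl-5-(RA)penta-2,4-dien-1-yl]cyclohex-4-ene-4-carboxylate
Product: 27 (1R,2S,3R,6S)-1,2-epoxy-4-(hydroxymethyl)-6-(TBSO)-1-[(1S,2Z,4E)-1-(TBSO)-3-methyl-5-(RA)penta-2,4-dien-1-yl]cyclohex-4-en-3-ol (core locants)
Conditions: DIBAL-H (4 equiv), CH2Cl2, −78 °C; aq. Rochelle salt
Reagents that add atoms: none
Why: DIBAL-H 1,2-reduction of the conjugated ester to the allylic alcohol is faster at −78 °C than any attack on the oxirane and touches no stereocentre.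

Step 20
Reactants: 27 (1R,2S,3R,6S)-1,2-epoxy-4-(hydroxymethyl)-6-(TBSO)-1-[(1S,2Z,4E)-1-(TBSO)-3-methyl-5-(RA)penta-2,4-dien-1-yl]cyclohex-4-en-3-ol
Product: 28 target CNP0389279.1
Conditions: HF·pyridine, pyridine, THF, 0 °C to rt
Reagents that add atoms: none
Why: Buffered fluoride-mediated desilylation under weakly acidic conditions avoids alkoxide formation and thereby Payne migration of the oxirane, and leaves all seven stereocentres untouched.

Compound list
1 | geranyl acetate | CC(C)=CCC/C(C)=C/COC(C)=O | starting material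
2 | (2E,6R)-6,7-epoxy-3,7-dimethyloct-2-en-1-yl acetate | CC1(C)O[C@@H]1CC/C(C)=C/COC(C)=O | intermediate
3 | [(1S,5R)-5-hydroxy-2,6,6-trimethylcyclohex-2-en-1-yl]methyl acetate | CC1=CC[C@@H](O)C(C)(C)[C@H]1COC(C)=O | intermediate
4 | (RA)methyl acetate | CC1=CC[C@@H](O[Si](C)(C)C(C)(C)C)C(C)(C)[C@H]1COC(C)=O | intermediate
5 | (RA)methanol | CC1=CC[C@@H](O[Si](C)(C)C(C)(C)C)C(C)(C)[C@H]1CO | intermediate
6 | (1S,5R)-5-(TBSO)-2,6,6-trimethylcyclohex-2-ene-1-carbaldehyde | CC1=CC[C@@H](O[Si](C)(C)C(C)(C)C)C(C)(C)[C@H]1C=O | intermediate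
7 | 2-[(E)-2-(RA)ethenyl]-4,4,5,5-tetramethyl-1,3,2-dioxaborolane | CC1=CC[C@@H](O[Si](C)(C)C(C)(C)C)C(C)(C)[C@H]1/C=C/B2OC(C)(C)C(C)(C)O2 | intermediate
8 | but-2-yn-1-ol | CC#CCO | starting material
9 | sodium alkenylalanate (five-membered 1,2-oxaaluminate, not isolated) | CC1=CCO[Al-]1(OCCOC)OCCOC.[Na+] | intermediate
10 | (Z)-3-iodobut-2-en-1-ol | C/C(I)=C/CO | intermediate
11 | (2Z,4E)-3-methyl-5-(RA)penta-2,4-dien-1-ol | CC1=CC[C@@H](O[Si](C)(C)C(C)(C)C)C(C)(C)[C@H]1/C=C/C(C)=C\CO | intermediate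
12 | (2Z,4E)-3-methyl-5-(RA)penta-2,4-dienal | CC1=CC[C@@H](O[Si](C)(C)C(C)(C)C)C(C)(C)[C@H]1/C=C/C(C)=C\C=O | intermediate
13 | triethyl(prop-2-yn-1-yloxy)silane | C#CCO[Si](CC)(CC)CC | starting material
14 | (4S,5Z,7E)-6-methyl-8-(RA)-1-(triethylsilyloxy)octa-5,7-dien-2-yn-4-ol | CC1=CC[C@@H](O[Si](C)(C)C(C)(C)C)C(C)(C)[C@H]1/C=C/C(C)=C\[C@H](O)C#CCO[Si](CC)(CC)CC | intermediate
15 | (2Z,4S,5Z,7E)-6-methyl-8-(RA)-3-(tributylstannyl)-1-(triethylsilyloxy)octa-2,5,7-trien-4-ol (not isolated) | CC1=CC[C@@H](O[Si](C)(C)C(C)(C)C)C(C)(C)[C@H]1/C=C/C(C)=C\[C@H](O)/C(=C/CO[Si](CC)(CC)CC)[Sn](CCCC)(CCCC)CCCC | intermediate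
16 | (2Z,4S,5Z,7E)-3-iodo-6-methyl-8-(RA)-1-(triethylsilyloxy)octa-2,5,7-trien-4-ol | CC1=CC[C@@H](O[Si](C)(C)C(C)(C)C)C(C)(C)[C@H]1/C=C/C(C)=C\[C@H](O)/C(I)=C/CO[Si](CC)(CC)CC | intermediate
17 | dilithio species (lithium alkoxide at O7, alkenyllithium at C1, not isolated) | CC1=CC[C@@H](O[Si](C)(C)C(C)(C)C)C(C)(C)[C@H]1/C=C/C(C)=C\[C@H](O[Li])/C([Li])=C/CO[Si](CC)(CC)CC | intermediate
18 | (2Z)-2-[(1S,2Z,4E)-1-hydroxy-3-methyl-5-(RA)penta-2,4-dien-1-yl]-4-(triethylsilyloxy)but-2-enal | CC1=CC[C@@H](O[Si](C)(C)C(C)(C)C)C(C)(C)[C@H]1/C=C/C(C)=C\[C@H](O)/C(C=O)=C/CO[Si](CC)(CC)CC | intermediate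
19 | methyl propiolate | C#CC(=O)OC | starting material
20 | methyl (4S,5Z)-4-hydroxy-5-[(1S,2Z,4E)-1-hydroxy-3-methyl-5-(RA)penta-2,4-dien-1-yl]-7-(triethylsilyloxy)hept-5-en-2-ynoate | CC1=CC[C@@H](O[Si](C)(C)C(C)(C)C)C(C)(C)[C@H]1/C=C/C(C)=C\[C@H](O)/C(=C/CO[Si](CC)(CC)CC)[C@@H](O)C#CC(=O)OC | intermediate
21 | 4-O-TBS ether of 20 (O7 free) | CC1=CC[C@@H](O[Si](C)(C)C(C)(C)C)C(C)(C)[C@H]1/C=C/C(C)=C\[C@H](O)/C(=C/CO[Si](CC)(CC)CC)[C@@H](O[Si](C)(C)C(C)(C)C)C#CC(=O)OC | intermediate
22 | methyl (4S)-4-(TBSO)-4-{(2S,3S)-2-[(1S,2Z,4E)-1-hydroxy-3-methyl-5-(RA)penta-2,4-dien-1-yl]-3-[(triethylsilyloxy)methyl]oxiran-2-yl}but-2-ynoate | CC1=CC[C@@H](O[Si](C)(C)C(C)(C)C)C(C)(C)[C@H]1/C=C/C(C)=C\[C@H](O)[C@@]1(O[C@H]1CO[Si](CC)(CC)CC)[C@@H](O[Si](C)(C)C(C)(C)C)C#CC(=O)OC | intermediate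
23 | O7-TBS ether of 22, oxirane (2R,3S) | CC1=CC[C@@H](O[Si](C)(C)C(C)(C)C)C(C)(C)[C@H]1/C=C/C(C)=C\[C@H](O[Si](C)(C)C(C)(C)C)[C@@]1(O[C@H]1CO[Si](CC)(CC)CC)[C@@H](O[Si](C)(C)C(C)(C)C)C#CC(=O)OC | intermediate
24 | methyl (4S)-4-(TBSO)-4-{(2R,3R)-3-formyl-2-[(1S,2Z,4E)-1-(TBSO)-3-methyl-5-(RA)penta-2,4-dien-1-yl]oxiran-2-yl}but-2-ynoate | CC1=CC[C@@H](O[Si](C)(C)C(C)(C)C)C(C)(C)[C@H]1/C=C/C(C)=C\[C@H](O[Si](C)(C)C(C)(C)C)[C@@]1(O[C@H]1C=O)[C@@H](O[Si](C)(C)C(C)(C)C)C#CC(=O)OC | intermediate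
25 | copper(I) allenolate of 24 (phosphine-ligated, not isolated) | CC1=CC[C@@H](O[Si](C)(C)C(C)(C)C)C(C)(C)[C@H]1/C=C/C(C)=C\[C@H](O[Si](C)(C)C(C)(C)C)[C@@]1(O[C@H]1C=O)[C@@H](O[Si](C)(C)C(C)(C)C)C=C=C(OC)O[Cu] | intermediate
26 | methyl (1R,2S,3R,6S)-1,2-epoxy-3-hydroxy-6-(TBSO)-1-[(1S,2Z,4E)-1-(TBSO)-3-methyl-5-(RA)penta-2,4-dien-1-yl]cyclohex-4-ene-4-carboxylate (core locants) | CC1=CC[C@@H](O[Si](C)(C)C(C)(C)C)C(C)(C)[C@H]1/C=C/C(C)=C\[C@H](O[Si](C)(C)C(C)(C)C)[C@]12O[C@H]1[C@H](O)C(C(=O)OC)=C[C@@H]2O[Si](C)(C)C(C)(C)C | intermediate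
27 | (1R,2S,3R,6S)-1,2-epoxy-4-(hydroxymethyl)-6-(TBSO)-1-[(1S,2Z,4E)-1-(TBSO)-3-methyl-5-(RA)penta-2,4-dien-1-yl]cyclohex-4-en-3-ol (core locants) | CC1=CC[C@@H](O[Si](C)(C)C(C)(C)C)C(C)(C)[C@H]1/C=C/C(C)=C\[C@H](O[Si](C)(C)C(C)(C)C)[C@]12O[C@H]1[C@H](O)C(CO)=C[C@@H]2O[Si](C)(C)C(C)(C)C | intermediate
28 | CNP0389279.1, (1R,2S,3R,6S)-1,2-epoxy-4-(hydroxymethyl)-1-{(1S,2Z,4E)-1-hydroxy-5-[(1S,5R)-5-hydroxy-2,6,6-trimethylcyclohex-2-en-1-yl]-3-methylpenta-2,4-dien-1-yl}cyclohex-4-ene-3,6-diol (core locants) | CC1=CC[C@@H](O)C(C)(C)[C@H]1/C=C/C(C)=C\[C@H](O)[C@]12O[C@H]1[C@H](O)C(CO)=C[C@@H]2O | target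

Total step count: 20.
Longest linear sequence: 19 steps (steps 1–6 and 8–20).

Steps most likely to fail

Step 18 (Proposed new method). The copper hydride may reduce the oxirane carbaldehyde in a 1,2-sense before it reaches the alkynoate. The allenolate may be protonated or reduced further before the C3–C4 bond forms. Closure may also run through the rotamer that places O3 syn to the oxirane. The fallback sets out from 24. Lindlar semihydrogenation of the alkynoate gives the Z-enoate aldehyde F1. A trialkylphosphine (PMe3 or PBu3) then effects a known intramolecular Morita–Baylis–Hillman closure: the phosphine adds to C5, the enolate carbon C4 adds to C3, and the phosphine leaves. This needs no hydride and comes back to the route at 26.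

Step 11. The Cp*Ru fragment may be tied up by the 1,3-diene so that turnover stalls. Regiocontrol may erode because both propargylic positions carry oxygen. Iodine may attack the diene during the destannylation. The fallback sets out from 14 and uses aluminium instead of ruthenium and tin. Alkoxide-directed trans-hydroalumination with LiAlH4 and a small amount of AlCl3 places aluminium on the alkyne carbon next to the carbinol. Iodinolysis at low temperature then comes back to the route directly at 16, without any new compound.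

Step 14. Discrimination between the two secondary hydroxyls may be poor, or the silyl group may migrate between the 1,3-related oxygens, so that O7 is blocked and the directed epoxidation loses its handle. The fallback sets out from 20 and gives up O7 as the directing group. Exhaustive silylation (TBSOTf, 2,6-lutidine) gives the bis-TBS ether F2. Mild methanolysis (PPTS, MeOH) of the primary TES ether gives the primary allylic alcohol F3. Sharpless epoxidation, now directed by the C3 hydroxyl (Ti(Oi-Pr)4, L-(+)-DET, t-BuOOH), gives the epoxy alcohol F4. Dess–Martin oxidation comes back to the route at 24.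

Further compounds
F1 | step 18 | methyl (2Z,4S)-4-(TBSO)-4-{(2S,3R)-3-formyl-2-[(1S,2Z,4E)-1-(TBSO)-3-methyl-5-(RA)penta-2,4-dien-1-yl]oxiran-2-yl}but-2-enoate | CC1=CC[C@@H](O[Si](C)(C)C(C)(C)C)C(C)(C)[C@H]1/C=C/C(C)=C\[C@H](O[Si](C)(C)C(C)(C)C)[C@@]1(O[C@H]1C=O)[C@@H](O[Si](C)(C)C(C)(C)C)/C=C\C(=O)OC
F0 | step 11 | none | none
F2 | step 14 | methyl (4S,5Z)-4-(TBSO)-5-[(1S,2Z,4E)-1-(TBSO)-3-methyl-5-(RA)penta-2,4-dien-1-yl]-7-(triethylsilyloxy)hept-5-en-2-ynoate | CC1=CC[C@@H](O[Si](C)(C)C(C)(C)C)C(C)(C)[C@H]1/C=C/C(C)=C\[C@H](O[Si](C)(C)C(C)(C)C)/C(=C/CO[Si](CC)(CC)CC)[C@@H](O[Si](C)(C)C(C)(C)C)C#CC(=O)OC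
F3 | step 14 | methyl (4S,5Z)-4-(TBSO)-5-[(1S,2Z,4E)-1-(TBSO)-3-methyl-5-(RA)penta-2,4-dien-1-yl]-7-hydroxyhept-5-en-2-ynoate | CC1=CC[C@@H](O[Si](C)(C)C(C)(C)C)C(C)(C)[C@H]1/C=C/C(C)=C\[C@H](O[Si](C)(C)C(C)(C)C)/C(=C/CO)[C@@H](O[Si](C)(C)C(C)(C)C)C#CC(=O)OC
F4 | step 14 | methyl (4S)-4-(TBSO)-4-{(2R,3S)-3-(hydroxymethyl)-2-[(1S,2Z,4E)-1-(TBSO)-3-methyl-5-(RA)penta-2,4-dien-1-yl]oxiran-2-yl}but-2-ynoate | CC1=CC[C@@H](O[Si](C)(C)C(C)(C)C)C(C)(C)[C@H]1/C=C/C(C)=C\[C@H](O[Si](C)(C)C(C)(C)C)[C@@]1(O[C@H]1CO)[C@@H](O[Si](C)(C)C(C)(C)C)C#CC(=O)OC
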